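The route depends on disconnecting C6–C7 of ring A. Three adjacent ring B carbons, C5 (gem-dimethyl), C6 (spiro) and C1 (methyl-bearing), already sit side by side, in the correct absolute sense, at the cyclopropane of (−)-thujopsene. Dilute acid should open its vinylcyclopropane to a ring-expanded C6 cation and contract the seven-membered ring by a 1,2-shift of C7. One operation thus creates ring A, the spiro stereocentre and the C1=C2 alkene. The precursor is the commercial tricyclic sesquiterpene itself, only distilled. Afterwards ring A becomes the bromoalkene by way of a C10 ketone, and ring B is oxidised at C3, brominated at C4, reduced, and inverted at C3.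

Key step: step 1

Numbering: ring B = C1 (sp2, bears CH3), C2, C3 (carbinol), C4 (CHBr), C5 (CMe2), C6 (spiro). Ring A = C6, C7, C8, C9 (sp2, bears CH3), C10 (CBr), C11. The faces of ring B are named after the ring A methylene standing on them. In the target, Br lies on the C11 face and OH on the C7 face (trans).
Atom map of step 1 (thujopsene locant → route locant): 8a→6, 8→5, 4a→1, 5→2, 6→3, 7→4, 4→7, 3→8, 2→9, 1a→10, 1→11.
Assumption: commercial 1 is the enantiopure (1aS,4aS,8aS) form, and the optical purity of 5 is checked by chiral GC before it is carried on.

Step 1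
Reactants: 1 (−)-thujopsene
Product: 5 (6R)-α-chamigrene, via cyclopropylcarbinyl cation 2 (not isolated), via ring-expanded homoallyl cation 3 (not isolated), via chamigrenyl cation 4 (not isolated)
Conditions: HClO4 (0.02 M), dioxane–H2O 4:1, reflux, GC control, NaHCO3 quench before full conversion; AgNO3–SiO2 chromatography
Reagents that add atoms: none
Why: The alkene of 1 is protonated at C8 far more readily than an ordinary trisubstituted alkene because it gives the tertiary cyclopropylcarbinyl cation 2, whose internal cyclopropane bond C6–C10 breaks with release of strain to give the homoallyl cation 3 (charge on C6, seven-membered ring, C9=C10 alkene already in place). C7 then moves from C1 to C6 to give the tertiary cation 4, and loss of a C2 proton gives the endocyclic alkene of 5. The closest known reaction type is the acid-catalysed cyclopropylcarbinyl–homoallyl rearrangement followed by a Wagner–Meerwein shift, which is documented for thujopsene itself. Ring A (six-membered carbocycle) arises by ring contraction: a suprafacial 1,2-alkyl shift inside the seven-membered ring forms C6–C7, so no open-chain cyclisation is involved. C6 is controlled by the angular stereocentre C1 of 3: C7 is bound to C1 on the ring B face that the C6–C10 bond has just left and can only slide across that face, so the chirality of C1 is transcribed into C6 (R) as C1 becomes planar. The step needs the C7 shift to beat methyl migration and water capture, endocyclic to beat exocyclic proton loss, and the ring A alkene of 5 to stay unprotonated (a C9 cation makes ring A symmetric, which racemises C6, and is also trapped by C1=C2); the seven-membered tether aligns C1–C7 with the empty orbital, water capture and exocyclic loss are reversible under the conditions, and low acidity plus early quenching protects 5.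

Step 2
Reactants: 5 (6R)-α-chamigrene
Product: 7 (6R,9S,10S)-chamigr-1-en-10-ol, via B-alkyl-9-BBN adduct 6 (not isolated)
Conditions: 9-BBN (1.2 equiv), THF, 65 °C; then NaOH, H2O2, 0 °C → rt
Reagents that add atoms: hydrogen peroxide, OO (oxygen on C10); 9-BBN, B1C2CCCC1CCC2 (boron fragment, present only in 6)
Why: Brown hydroboration–oxidation: the bulky borane should add only to the ring A alkene (C1=C2 adjoins quaternary C6 and is screened on both faces by C7 and C11), placing boron on the less substituted C10 by syn addition from the ring A face remote from the C1 methyl, with retention on oxidation and without any C9 cation that C1=C2 could capture; C9 and C10 are erased in steps 3 and 4, so a minor facial isomer converges.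

Step 3
Reactants: 7 (6R,9S,10S)-chamigr-1-en-10-ol
Product: 8 (6R,9S)-chamigr-1-en-10-one
Conditions: (n-Pr4N)RuO4 (5 mol %), NMO, 4 Å molecular sieves, CH2Cl2, rt
Reagents that add atoms: none
Why: Ley–Griffith oxidation turns the secondary alcohol into the ketone under neutral conditions that leave the acid-sensitive C1=C2 alkene and C6 untouched.

Step 4
Reactants: 8 (6R,9S)-chamigr-1-en-10-one
Product: 10 (6R)-chamigra-1,9-dien-10-yl triflate, via bromomagnesium enolate 9 (not isolated)
Conditions: i-Pr2NMgBr (from EtMgBr + i-Pr2NH), Et2O–THF, rt (equilibration); then PhNTf2, rt → 40 °C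
Reagents that add atoms: N-phenylbis(trifluoromethanesulfonimide), O=S(=O)(N(c1ccccc1)S(=O)(=O)C(F)(F)F)C(F)(F)F; ethylmagnesium bromide, CC[Mg]Br (Mg and Br present only in 9)
Why: Thermodynamic enolate trapping: the magnesium amide equilibrates the enolates toward the tetrasubstituted C9=C10 isomer (C11 is neopentylic and would give the less substituted enolate), and O-sulfonylation fixes the double bond where the target needs it, so C6 keeps its sense.

Step 5
Reactants: 10 (6R)-chamigra-1,9-dien-10-yl triflate
Product: 11 (6R)-3-oxochamigra-1,9-dien-10-yl triflate
Conditions: CrO3, 3,5-dimethylpyrazole, CH2Cl2, −20 °C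
Reagents that add atoms: chromium trioxide, O=[Cr](=O)=O
Why: Allylic oxidation with the CrO3–dimethylpyrazole complex: C3 is the only ring methylene allylic to the electron-rich C1=C2 alkene (C6 is quaternary), whereas the triflate strongly deactivates the ring A alkene and its allylic C–H bonds toward the electrophilic oxidant, which is why this step precedes the triflate–bromide exchange.

Step 6
Reactants: 11 (6R)-3-oxochamigra-1,9-dien-10-yl triflate
Product: 12 (6R)-10-bromochamigra-1,9-dien-3-one
Conditions: [Cp*Ru(MeCN)3]OTf (5 mol %), LiBr, 1,3-dimethyl-2-imidazolidinone, 60 °C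
Reagents that add atoms: lithium bromide, [Li+].[Br-]
Why: Ruthenium-catalysed halide exchange of an alkenyl triflate: insertion of the cationic Cp*Ru fragment into C10–O and delivery of bromide should replace OTf by Br without moving the C9=C10 double bond, the enone being a spectator.

Step 7
Reactants: 12 (6R)-10-bromochamigra-1,9-dien-3-one; 13 N-bromosuccinimide
Product: 16 (4S,6S)-4,10-dibromochamigra-1,9-dien-3-one, via lithium dienolate 14 (not isolated), via silyl dienol ether 15 (not isolated)
Conditions: LiN(i-Pr)2, THF, −78 °C; Me3SiCl, −78 → 0 °C, volatiles removed; NBS, THF, −78 → 0 °C; then DBU (0.1 equiv), CH2Cl2, rt (C4 equilibration)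
Reagents that add atoms: N-bromosuccinimide, O=C1CCC(=O)N1Br; chlorotrimethylsilane, C[Si](C)(C)Cl (silyl group present only in 15); lithium diisopropylamide, [Li]N(C(C)C)C(C)C (Li present only in 14)
Why: Kinetic α′-deprotonation, silylation and electrophilic bromination of the silyl dienol ether is the standard α′-halogenation of an enone, and because C5 is quaternary no HBr loss is possible, so base-catalysed enolisation can settle C4 as the equatorial bromide of the preferred ring B sofa, in which the flattened C11–C10 arm (no axial hydrogen on C10) lies pseudo-equatorial beside the C1 methyl and C7 is pseudo-axial, which places bromine on the C11 face (the C6 descriptor changes to S by priority only).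

Step 8
Reactants: 16 (4S,6S)-4,10-dibromochamigra-1,9-dien-3-one
Product: 17 (3R,4S,6S)-4,10-dibromochamigra-1,9-dien-3-ol (cis-bromohydrin)
Conditions: i-Bu2AlH, CH2Cl2, −78 °C; aqueous potassium sodium tartrate
Reagents that add atoms: none
Why: 1,2-Reduction of the enone (C1 is fully substituted, so no conjugate path): the bulky hydride should reach C3 from the C7 face because the C11 face is closed by the axial C5 methyl (1,3 to C3) and the equatorial bromine, so the hydroxyl ends on the C11 face, cis to bromine; this natural bias is accepted here and corrected in step 9 instead of being opposed.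

Step 9
Reactants: 17 (3R,4S,6S)-4,10-dibromochamigra-1,9-dien-3-ol
Product: 18 (3S,4S,6S)-4,10-dibromochamigra-1,9-dien-3-yl 4-nitrobenzoate
Conditions: 4-O2NC6H4CO2H, PPh3, DIAD, THF, 0 °C → rt
Reagents that add atoms: 4-nitrobenzoic acid, O=C(O)c1ccc(cc1)[N+](=O)[O-]
Why: Mitsunobu inversion: the activated pseudo-axial allylic C3–O bond is displaced by carboxylate from the open C7 face in an SN2 process that sets the trans relation, since bromine is cis to the leaving group and cannot participate, and SN2′ attack at C1 is blocked by full substitution next to C6; the crystalline ester also allows isomeric purity to be upgraded.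

Step 10
Reactants: 18 (3S,4S,6S)-4,10-dibromochamigra-1,9-dien-3-yl 4-nitrobenzoate
Product: 19 target, (3S,4S,6S)-4,10-dibromo-1,5,5,9-tetramethylspiro[5.5]undeca-1,9-dien-3-ol
Conditions: K2CO3 (0.1 equiv), MeOH, 0 °C
Reagents that add atoms: none
Why: Base-catalysed transesterification cleaves the acyl–oxygen bond and so leaves C3 untouched, while catalytic carbonate at 0 °C keeps the alkoxide concentration low and the diequatorial bromohydrin would have to force bromine against C11 to reach the diaxial geometry needed for epoxide closure.

Compound list
1 | (−)-thujopsene, (1aS,4aS,8aS)-2,4a,8,8-tetramethyl-1,1a,4,4a,5,6,7,8-octahydrocyclopropa[d]naphthalene | CC1=CC[C@]2(C)CCCC(C)(C)[C@@]23C[C@@H]13 | starting material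
2 | protonated thujopsene, tertiary cyclopropylcarbinyl cation with the charge on future C9 | C[C+]1CC[C@]2(C)CCCC(C)(C)[C@@]23C[C@@H]13 | intermediate
3 | ring-expanded bicyclo[5.4.0] homoallyl cation, charge on C6 between C5 (CMe2) and angular C1 (CH3), C9=C10 in the seven-membered ring | CC1=CC[C+]2C(C)(C)CCC[C@@]2(C)CC1 | intermediate
4 | chamigrenyl cation, spiro[5.5] skeleton with C6 set and the charge on C1 | C[C+]1CCCC(C)(C)[C@]12CCC(C)=CC2 | intermediate
5 | (6R)-α-chamigrene, (6R)-1,5,5,9-tetramethylspiro[5.5]undeca-1,9-diene | CC1=CCCC(C)(C)[C@]12CCC(C)=CC2 | intermediate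
6 | 9-(chamigr-1-en-10-yl)-9-borabicyclo[3.3.1]nonane, B on C10 and new H on C9 syn, on the ring A face away from C1, C9-CH3 trans to B | CC1=CCCC(C)(C)[C@]12CC[C@H](C)[C@@H](B3C4CCCC3CCC4)C2 | intermediate
7 | (6R,9S,10S)-1,5,5,9-tetramethylspiro[5.5]undec-1-en-10-ol (route numbering), C9-CH3 and C10-OH trans | CC1=CCCC(C)(C)[C@]12CC[C@H](C)[C@@H](O)C2 | intermediate
8 | (6R,9S)-1,5,5,9-tetramethylspiro[5.5]undec-1-en-10-one (route numbering) | CC1=CCCC(C)(C)[C@]12CC[C@H](C)C(=O)C2 | intermediate
9 | bromomagnesium C9=C10 enolate of 8 | CC1=CCCC(C)(C)[C@]12CCC(C)=C(O[Mg]Br)C2 | intermediate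
10 | (6R)-1,5,5,9-tetramethylspiro[5.5]undeca-1,9-dien-10-yl trifluoromethanesulfonate | CC1=CCCC(C)(C)[C@]12CCC(C)=C(OS(=O)(=O)C(F)(F)F)C2 | intermediate
11 | (6R)-1,5,5,9-tetramethyl-3-oxospiro[5.5]undeca-1,9-dien-10-yl trifluoromethanesulfonate | CC1=CC(=O)CC(C)(C)[C@]12CCC(C)=C(OS(=O)(=O)C(F)(F)F)C2 | intermediate
12 | (6R)-10-bromo-1,5,5,9-tetramethylspiro[5.5]undeca-1,9-dien-3-one | CC1=CC(=O)CC(C)(C)[C@]12CCC(C)=C(Br)C2 | intermediate
13 | N-bromosuccinimide | O=C1CCC(=O)N1Br | starting material
14 | lithium cross-conjugated dienolate of 12 (C3–OLi, C3=C4) | CC1=CC(O[Li])=CC(C)(C)[C@]12CCC(C)=C(Br)C2 | intermediate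
15 | 3-trimethylsilyloxy-1,3-diene of ring B (silyl dienol ether of 12) | CC1=CC(O[Si](C)(C)C)=CC(C)(C)[C@]12CCC(C)=C(Br)C2 | intermediate
16 | (4S,6S)-4,10-dibromo-1,5,5,9-tetramethylspiro[5.5]undeca-1,9-dien-3-one, C4-Br equatorial on the C11 face | CC1=CC(=O)[C@@H](Br)C(C)(C)[C@]12CCC(C)=C(Br)C2 | intermediate
17 | (3R,4S,6S)-4,10-dibromo-1,5,5,9-tetramethylspiro[5.5]undeca-1,9-dien-3-ol, OH and Br both on the C11 face | CC1=C[C@@H](O)[C@@H](Br)C(C)(C)[C@]12CCC(C)=C(Br)C2 | intermediate
18 | (3S,4S,6S)-4,10-dibromo-1,5,5,9-tetramethylspiro[5.5]undeca-1,9-dien-3-yl 4-nitrobenzoate, ester oxygen on the C7 face | CC1=C[C@H](OC(=O)c3ccc(cc3)[N+](=O)[O-])[C@@H](Br)C(C)(C)[C@]12CCC(C)=C(Br)C2 | intermediate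
19 | (3S,4S,6S)-4,10-dibromo-1,5,5,9-tetramethylspiro[5.5]undeca-1,9-dien-3-ol | CC1=C[C@H](O)[C@@H](Br)C(C)(C)[C@]12CCC(C)=C(Br)C2 | target

Total step count: 10. Longest linear sequence: 10 steps, from 1.

Steps most likely to fail

Risk 1, step 1.
- **What may go wrong:** The cation manifold may leak through water capture at C6, exocyclic proton loss at the C1 methyl, or onward cyclisation of the product. Slow protonation of the ring A alkene would also erode optical purity.
- **Fallback:** The event is split in two, setting out from 1. Hydration with aqueous oxalic acid in dioxane at moderate temperature should stop at the crystalline tertiary alcohol widdrol F1. Here water adds to C6 of cation 3 anti to the departing C6–C10 bond, so the hydroxyl is cis to the angular methyl, and F1 is purified by crystallisation.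
- **Return to the route:** F1 is then ionised in a water-free medium (catalytic camphorsulfonic acid, molecular sieves, CH2Cl2, 0 °C). Cation 3 is then generated at low temperature from a C–O bond, cannot be recaptured by water, and contracts to 5, where the route is rejoined.

Risk 2, step 7.
- **What may go wrong:** The two faces of ring B differ only in which ring A arm they carry, so facial discrimination at C4 may be poor. Bromine may also be exchanged between enolates during equilibration.
- **Fallback:** Enolate bromination and the later C3 inversion are abandoned, and both centres are made by anti addition, setting out from 12. Luche reduction (NaBH4, CeCl3·7H2O, MeOH, 0 °C) gives the ring B allylic alcohol F5 (either C3 epimer). Acid-catalysed dehydration under equilibrating conditions (catalytic TsOH, benzene, reflux) gives the endocyclic ring B 1,3-diene F6.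
- **Return to the route:** NBS in aqueous acetone at 0 °C adds bromine to the diene terminus C4 and water to the allylic C3 from the opposite face. The trans relation is then fixed by mechanism, and only facial isomers need separating. The route is rejoined at 19, and steps 8 to 10 fall away.

Risk 3, step 5.
- **What may go wrong:** Hydrogen abstraction from the ring A allylic positions or the C1 methyl may compete, and conversion at the hindered alkene may be sluggish.
- **Fallback:** C–H oxidation is replaced by chemistry that depends only on alkene nucleophilicity, setting out from 10. mCPBA (NaHCO3, CH2Cl2, 0 °C) should epoxidise only C1=C2 to the ring B epoxide F2. PhSeNa (from PhSeSePh and NaBH4, EtOH) opens it at the secondary C2 to the hydroxy selenide F3.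
- **Return to the route:** H2O2 oxidation and selenoxide syn-elimination can run only toward C3 because C1 bears no hydrogen, and this gives the tertiary allylic alcohol F4. Pyridinium chlorochromate, C5H5NH[CrO3Cl], then effects the Babler–Dauben oxidative 1,3-transposition to 11, where the route is rejoined.

Further compounds
F1 | step 1 | widdrol, C6 tertiary alcohol of the ring-expanded skeleton, OH cis to the angular methyl | CC1=CC[C@@]2(O)C(C)(C)CCC[C@@]2(C)CC1
F2 | step 5 | C1,C2-epoxide of 10 (epoxide face immaterial) | CC12OC1CCC(C)(C)[C@]23CCC(C)=C(OS(=O)(=O)C(F)(F)F)C3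
F3 | step 5 | C1-hydroxy C2-phenylselenide from F2 (C1 and C2 configuration immaterial) | CC1(O)C([Se]c3ccccc3)CCC(C)(C)[C@]12CCC(C)=C(OS(=O)(=O)C(F)(F)F)C2
F4 | step 5 | tertiary allylic alcohol, C1-OH with C2=C3 (C1 configuration immaterial) | CC1(O)C=CCC(C)(C)[C@]12CCC(C)=C(OS(=O)(=O)C(F)(F)F)C2
F5 | step 7 | (6R)-10-bromochamigra-1,9-dien-3-ol (either C3 epimer) | CC1=CC(O)CC(C)(C)[C@]12CCC(C)=C(Br)C2
F6 | step 7 | (6S)-10-bromochamigra-1,3,9-triene | CC1=CC=CC(C)(C)[C@]12CCC(C)=C(Br)C2
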